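Start from the branches.

    X → D (k1 = 5.6 × 10⁻⁵ s⁻¹)
    X + X ⇌ X2 (K2 = 110 M⁻¹, k2 = 1.7 × 10⁻⁴ M⁻¹ s⁻¹)
    X ⇌ G (K3 = 21, k3 = 1.3 × 10⁻⁴ s⁻¹)

| setting | spring | autumn | dusk | summer | midnight |
|---|---|---|---|---|---|
| X | 0.050 M | 0.10 M | 0.20 M | 0.40 M | 0.80 M |
| time | 8.0 h | 8.0 h | 8.0 h | 8.0 h | 8.0 h |

- a species is counted by the X in it: one X2 counts as two
- two of one species on the left: rate k times its square, two consumed each time
- "hardly changes" means that all values lie within two and a half points (for a concentration: within two and a half percent of the largest)
- run time (spring): 8.0 h

1. [D] at the end for spring, autumn, dusk, summer, midnight, in this order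
2. how the row runs (rises all the way / rises, then falls / falls, then rises / hardly changes / falls all the way)

- X leaves by the steps to D, G and X2, and the step to X2 spends two X each time, so it gains on the other steps as X rises. We call crossover concentration the level of X at which the step to X2 uses X as fast as the steps to D and G together: 0.547 M.
- Well below that level, the share of lost X that becomes D is 30.1%; at the crossover it is cut by a factor of 2. This running share is the selectivity.
- Summing it while X falls from the charge to nothing, with no X coming back, gives D = share × crossover × ln(1 + charge/crossover). We may carry the sum that far as a first estimate because the forward steps to D and G together have a time of 1.49 h, shorter than the run of 8.0 h; counting those forward steps alone, that time leaves a fraction 0.472% of the X unspent.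
- But G comes back. Its time for return is 44.9 h, longer than the run but not by enough to drop it. Over the 6.51 h after the first fall, we reckon that this return lifts D by a factor of 1.10, and we take the same factor for each charge.
- That factor assumes returning X escapes the step to X2. We test this on midnight, the flask with the largest charge: were its whole charge in G, the X held up would be 0.0266 M, far below the crossover. X2 returns more slowly than G, with a time of 180 h, so we drop it.
- Our row is 0.0159 M, 0.0305 M, 0.0565 M, 0.0996 M, 0.163 M. The logarithm grows with the charge, so our row rises, though our yield per charge falls from 31.7% at spring to 20.4% at midnight.
- The forecast gives 0.0155 M, 0.0297 M, 0.0554 M, 0.098 M, 0.163 M, and rises all the way: “D rises throughout, though less than proportionally”. Ours is higher at spring and level with it at midnight.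
- The flask gives 0.0154 M, 0.0297 M, 0.0552 M, 0.0976 M, 0.161 M, and rises all the way. At the end of midnight, X2 holds 37.5% of the X charged, against 4.24% at the end of spring. The crossover also reads the slope of the row: with u the charge over the crossover, the order of D in the charge is u divided by (1 + u) ln(1 + u). Autumn has u = 0.183, which gives 0.920, and the local order of the autumn flask stands at 0.92.

Its constants belong to no real substance, and the outcome is calculated.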